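## Structural features

The target is a flavan–flavan-3-ol dimer. An upper 7,3',4'-trihydroxyflavan (benzo ring A, pyran ring C, catechol ring B) is bonded through its C4 to C8 of ring D of a lower (−)-epigallocatechin unit (pyran ring F, pyrogallol ring E). There are four stereocentres: lower C2 and C3 are adjacent and cis (2R,3R), and upper C2 (S) and C4 (R) stand in a 1,3-relationship across the C3 methylene with their aryl groups trans. Upper C4 is a crowded methine carrying two aryl carbons (C4a of ring A and C8 of ring D, the latter flanked by two oxygen-bearing carbons) and one CH2, with no neighbouring heteroatom through which its configuration could be relayed. The nine free hydroxyls, above all the pyrogallol ring E, are sensitive to air and base; lower C2 epimerises under base once the para phenol of ring E is free. The benzylic O1–C2 ethers and the C4–C8 bond between the units are cleaved by strong acid. The real difficulty is to create C4 next to an existing chiral unit and then to place ring B at C2 trans to ring D, an arrangement that hydride reduction of a cyclic oxocarbenium ion would not be expected to favour. The handle is that C4 is bonded to C4a, which is ortho to the O1-bearing carbon C8a: with ring C opened at O1–C2, C4 is the exocyclic carbon of an ortho-quinone methide of ring A, an electrophile at which C3–C4 and the C4 configuration can be set by a chiral acid.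

## Logic of the disconnections

15 ⇒ 14. The nine O–H bonds are traced back to nine O–benzyl bonds. One protecting group for every phenol and for the lower 3-hydroxyl means one neutral hydrogenolysis at the end, with no acid or base on the free polyphenol. The demand is that benzyl ethers survive every earlier step, and that the cyclic benzylic ethers O1–C2 of rings C and F are not hydrogenolysed.

14 ⇒ 13. The O1–C2 bond of ring C is cut, giving a phenol and a secondary benzylic carbinol. Closing this bond by Mitsunobu displacement sets C2 by inversion of a carbinol whose configuration is chosen by a reagent, so the 2,4-trans arrangement does not depend on the ring's own bias. The demand is a clean SN2 event at an electron-rich benzylic centre.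

13 ⇒ 12. The C2–H bond is removed, giving the aryl ketone. The gain is that the C2 configuration is reduced to the choice of a reduction catalyst. The demand is catalyst control next to a free phenol and a remote C4 centre.

12 ⇒ 8 + 10 (through 11). The C3–C4 bond is cut at the carbon that is the methide carbon of 11. This separates the whole ring B/C2/C3 portion as an acetophenone enol equivalent and leaves a benzhydrol whose carbinol configuration is irrelevant. It is the cut of greatest simplification and it creates C4. The forward step must distinguish the two faces of the methide carbon and must outrun self-condensation of the electron-rich partners.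

8 ⇒ 4 + 5 (through 6 and 7). The bond between the carbinol carbon and C8 of ring D is cut, giving an aryl nucleophile and an aldehyde. The demand is a regiodefined metalation at C8 and addition to an aldehyde whose ortho phenol must be masked in the flask.

4 ⇒ 3 ⇒ 2 ⇒ 1. The C8–Br bond and six O–benzyl bonds are removed in turn. Both stereocentres of the lower unit are bought with 1; the demands are C8 over C6 selectivity in the bromination and no epimerisation of C2 during benzylation.

10 ⇒ 9. The O–Si bond is removed; the methyl ketone has only one enolisable side.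

## Other disconnections considered

Alternative 1: Ring C is cut at C4–C4a and O1–C2 with C2 at the aldehyde level. This leads to the ring D cinnamaldehyde A1, (E)-3-(hexa-O-benzylepigallocatechin-8-yl)prop-2-enal, and 3-(benzyloxy)phenol A2.
- Forward step: a diarylprolinol silyl ether forms the iminium ion of A1; A2 attacks its β-carbon through the position ortho to OH and para to OBn, and the phenol then closes onto the freed aldehyde to give lactol A3 with C4 set by the amine.
- In favour: two bonds and ring C form in one operation under a well-understood face-shielding model. A1 is a stable, chromatographable aldehyde, whereas 8 ionises easily; on robustness of the key-step substrate the alternative is the better one.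
- Against: the β-carbon of A1 is conjugated with the trialkoxy ring D and flanked by two ortho substituents, so the iminium ion should be a weak electrophile. 3-Alkoxyphenols sit at the low end of the nucleophiles this catalysis serves and can also react at other ring positions. Above all, ring B is missing: opening A3 with a ring B aryl organometallic would give 13 and its C2 epimer without control, so re-oxidation to 12 and the reduction of step 7 would still be needed.
- Comparison: both plans set the same carbon under catalyst control with ring D in place. The alternative makes C4–C4a instead of C3–C4 and closes a ring that must be reopened. From 4, reaching 12 would take about five steps (formylation, olefination, annulation, aryl addition, oxidation) against two in the chosen plan.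

Alternative 2: No skeletal bond is cut; the lower C3–H bond is disconnected, tracing the lower carbinol to flavan-3-one A4, whose C2 epimerises through its enol.
- Forward step: RuCl(p-cymene)(TsDPEN) with formic acid and triethylamine reduces A4 under dynamic kinetic resolution to A5, the octa-O-benzyl compound with free lower 3-hydroxyl and the cis (2R,3R) pair.
- In favour: hydride delivery anti to the C2 aryl group leads naturally to the cis pair. The lower unit would no longer have to come from enantiopure 1 and could be taken from the 2,3-trans series or a racemate; on supply the alternative is the better one. The free 3-hydroxyl of A5 is a handle for late 3-O-acylation, also a point in its favour for analogues. The final debenzylation is equal in both plans.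
- Against: it forms no bond of the skeleton and leaves C4 and ring C unsolved, so it can only be added to a plan, not replace the key step. Since 1 already carries both centres, it would cost an oxidation and a reduction. Flavan-3-ones also enolise toward C4 and are air-sensitive, and the quinone methide chemistry would have to tolerate a ketone or a differently protected 3-oxygen.
- Comparison: mechanistically reliable, but aimed at the lesser stereochemical problem and about two steps longer when 1 is the source.

Alternative 3: The C8a–O1 bond of ring C is cut at the lactone level, leading from lactone A7 back to 6-benzyloxy-3-(hexa-O-benzylepigallocatechin-8-yl)indan-1-one A6.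
- Forward step: m-chloroperoxybenzoic acid buffered with NaHCO3 inserts oxygen between the carbonyl carbon and the ring A carbon with aryl migration, giving A7 without touching C4. A ring B aryllithium would then open A7 to 12, where the chosen route is rejoined.
- In favour: the migration is stereoretentive. A7 is a robust lactone with no hemiketal or dehydration ambiguity, so on handling it is better than 12. Ring B is introduced late from a common intermediate, which is equal or better for analogue work.
- Against: C4 must already be set in A6, for instance by an asymmetric conjugate arylation of the corresponding indenone with a C8-metalated form of 3, a hindered di-ortho-substituted nucleophile. The migrating ring A carbon is meta to the benzyloxy group and gets no para-donor help, so aryl over methylene migration is less secure and may need a stronger peracid. Peracids threaten the electron-rich rings D and E, and mono-addition of an aryllithium to a lactone can over-add.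
- Comparison: the oxygen of ring C arrives by oxidation instead of being carried in the aldehyde, which costs at least three steps to A6 plus oxidation and opening, against two steps from 4 to 12 in the chosen plan.

Key step: step 6

Assumption: the sense of induction of the chiral phosphoric acid on this chiral substrate cannot be derived with certainty; the catalyst is defined as the enantiomer that gives the drawn C4 configuration.

## Route

Throughout, "hexa-O-benzylepigallocatechin-8-yl" means the (2R,3R)-3,5,7,3',4',5'-hexa-O-benzyl unit bonded through C8.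

Step 1
Reactants: 1 (−)-epigallocatechin
Product: 2 5,7,3',4',5'-penta-O-benzyl-(−)-epigallocatechin (3-hydroxyl free)
Conditions: BnBr (5.5 equiv), K2CO3, DMF, 0 °C → rt, argon, dark
Reagents that add atoms: benzyl bromide, BrCc1ccccc1
Why: Williamson etherification of the five phenols with a carbonate base that leaves the secondary 3-hydroxyl untouched; low temperature, exclusion of air and benzyl bromide present from the start should limit C-benzylation of ring D, oxidation of ring E and base-induced C2 epimerisation, so the (2R,3R) centres are carried over.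

Step 2
Reactants: 2 5,7,3',4',5'-penta-O-benzyl-(−)-epigallocatechin
Product: 3 3,5,7,3',4',5'-hexa-O-benzyl-(−)-epigallocatechin
Conditions: NaH, BnBr, Bu4NI (cat.), THF/DMF, 0 °C → rt
Reagents that add atoms: benzyl bromide, BrCc1ccccc1
Why: Williamson etherification of the secondary alkoxide; no phenoxide remains that could open ring F, so C2 and C3 are not at risk, and the capped 3-oxygen cannot interfere with the lithiation or the Mitsunobu step.

Step 3
Reactants: 3 3,5,7,3',4',5'-hexa-O-benzyl-(−)-epigallocatechin
Product: 4 8-bromo-3,5,7,3',4',5'-hexa-O-benzyl-(−)-epigallocatechin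
Conditions: NBS (1.0 equiv), CH2Cl2, −78 → −20 °C
Reagents that add atoms: N-bromosuccinimide, O=C1CCC(=O)N1Br
Why: Electrophilic aromatic bromination; ring D with three oxygen donors is far more reactive than ring E, and in 5,7-di-O-benzyl flavan-3-ol ethers this bromination is known to go to C8 before C6, one equivalent at low temperature avoiding the 6,8-dibromide.

Step 4
Reactants: 4 8-bromo-3,5,7,3',4',5'-hexa-O-benzyl-(−)-epigallocatechin; 5 4-(benzyloxy)-2-hydroxybenzaldehyde
Product: 8 (4-benzyloxy-2-hydroxyphenyl)(hexa-O-benzylepigallocatechin-8-yl)methanol (both carbinol epimers), via 8-lithio-hexa-O-benzylepigallocatechin 6 (not isolated), via sodium 5-benzyloxy-2-formylphenoxide 7 (not isolated)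
Conditions: 5, NaH (1.05 equiv), THF, 0 °C; separately 4, t-BuLi (2.0 equiv), THF, −78 °C; phenoxide solution (1.3 equiv) added to the aryllithium, −78 → −20 °C; pH 7 buffer quench; Et3N-deactivated silica
Reagents that add atoms: none
Why: Bromine–lithium exchange (the second equivalent of tert-butyllithium destroys tert-butyl bromide) gives a 2,6-dialkoxyaryllithium that adds 1,2 to the aldehyde, whose phenol is masked as the phenoxide so that no proton quenches the nucleophile; the new carbinol centre forms without control, which is harmless because step 6 erases it, and the neutral quench protects the easily ionised benzhydrol.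

Step 5
Reactants: 9 1-[3,4-bis(benzyloxy)phenyl]ethanone
Product: 10 1-[3,4-bis(benzyloxy)phenyl]-1-(trimethylsilyloxy)ethene
Conditions: TMSOTf, Et3N, CH2Cl2, 0 °C; pentane trituration, filtration, used crude and fresh
Reagents that add atoms: trimethylsilyl trifluoromethanesulfonate, C[Si](C)(C)OS(=O)(=O)C(F)(F)F
Why: Soft enolisation and O-silylation of a methyl aryl ketone with a single enolisable side (silyl enol ether formation); the trimethylsilyl group is kept because its easy transfer to water is what turns the catalyst over in step 6.

Step 6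
Reactants: 8 (4-benzyloxy-2-hydroxyphenyl)(hexa-O-benzylepigallocatechin-8-yl)methanol; 10 1-[3,4-bis(benzyloxy)phenyl]-1-(trimethylsilyloxy)ethene
Product: 12 (3R)-1-[3,4-bis(benzyloxy)phenyl]-3-(4-benzyloxy-2-hydroxyphenyl)-3-(hexa-O-benzylepigallocatechin-8-yl)propan-1-one, via ring A ortho-quinone methide 11 (not isolated)
Conditions: TRIP [3,3'-bis(2,4,6-triisopropylphenyl)-1,1'-binaphthyl-2,2'-diyl hydrogen phosphate] (10 mol%, enantiomer chosen for the configuration of 12), 10 (2.5 equiv), toluene/CH2Cl2, −40 °C, slow addition of 8, no drying agent; then aq. NaHCO3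
Reagents that add atoms: none
Why: The phosphoric acid protonates the benzylic hydroxyl of 8 and water leaves with push from the ortho phenol and the oxygen donors of rings A and D, so the quinone methide 11 forms at low temperature as a hydrogen-bonded or ion-paired complex with the chiral phosphate. The terminal carbon of 10 attacks the methide carbon, ring A rearomatises, and the silyl group of the resulting silyloxocarbenium ion passes to the water released in the first event, which returns the catalyst and leaves the ketone; a silyl ketal formed by a stepwise [4+2] path would collapse to the same ketone on work-up. The closest known reaction type is the chiral Brønsted acid-catalysed conjugate addition (Mukaiyama–Michael type) of enol derivatives to ortho-quinone methides generated from ortho-hydroxybenzhydrols. No ring is closed; one C–C bond (C3–C4) and one stereocentre (C4, R) are formed. The C4 configuration is decided by which face of the planar methide carbon the 3,3'-aryl groups of the bound phosphate leave open, that is by the catalyst, with the C2/C3 centres of ring F as a secondary matched or mismatched influence. The step needs face selectivity, attack through carbon of the enol silane, and intermolecular capture faster than Friedel–Crafts self-condensation or cyclodehydration of the product to a 4H-chromene; the di-ortho-substituted ring D, twisted out of the methide plane, keeps the methide carbon accessible, the single free phenol allows only one quinone methide, and the excess of 10 with slow addition of 8 keeps the electrophile dilute. The two C4 epimers are diastereomers, so a minor epimer can be removed by chromatography, and any cyclic hemiketal form of 12 is carried into step 7 with the open ketone.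

Step 7
Reactants: 12 (3R)-1-[3,4-bis(benzyloxy)phenyl]-3-(4-benzyloxy-2-hydroxyphenyl)-3-(hexa-O-benzylepigallocatechin-8-yl)propan-1-one
Product: 13 (1R,3R)-1-[3,4-bis(benzyloxy)phenyl]-3-(4-benzyloxy-2-hydroxyphenyl)-3-(hexa-O-benzylepigallocatechin-8-yl)propan-1-ol
Conditions: (S)-Me-CBS [(S)-1-methyl-3,3-diphenyltetrahydro-1H,3H-pyrrolo[1,2-c][1,3,2]oxazaborole] (0.5 equiv), BH3·SMe2 (2.2 equiv), THF, −20 °C; MeOH quench
Reagents that add atoms: none
Why: Corey–Bakshi–Shibata reduction; the aryl group acts as the large and the CH2 as the small ketone substituent, so the (S)-oxazaborolidine should deliver hydride to give the (R)-carbinol, the first equivalent of borane being consumed by the phenol and C4 being untouched.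

Step 8
Reactants: 13 (1R,3R)-1-[3,4-bis(benzyloxy)phenyl]-3-(4-benzyloxy-2-hydroxyphenyl)-3-(hexa-O-benzylepigallocatechin-8-yl)propan-1-ol
Product: 14 (2S,4R)-7,3',4'-tri-O-benzylflavan-(4→8)-3,5,7,3',4',5'-hexa-O-benzyl-(−)-epigallocatechin (nona-O-benzyl target)
Conditions: PPh3 (1.5 equiv), DIAD (1.5 equiv), toluene/THF, 0 °C → rt
Reagents that add atoms: none
Why: Intramolecular Mitsunobu etherification; the phenol protonates the betaine, the benzylic alcohol is activated as its alkoxyphosphonium ion and the phenoxide displaces it in a 6-exo-tet SN2 closure with inversion (R carbinol to S at C2), which places ring B trans to ring D while C4 is not involved.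

Step 9
Reactants: 14 (2S,4R)-7,3',4'-tri-O-benzylflavan-(4→8)-3,5,7,3',4',5'-hexa-O-benzyl-(−)-epigallocatechin
Product: 15 (2R,3R)-8-[(2S,4R)-2-(3,4-dihydroxyphenyl)-7-hydroxy-3,4-dihydro-2H-chromen-4-yl]-2-(3,4,5-trihydroxyphenyl)-3,4-dihydro-2H-chromene-3,5,7-triol (target)
Conditions: H2 (1 atm), Pd(OH)2/C, THF/MeOH 1:1, rt; filtration under argon, lyophilisation
Reagents that add atoms: none
Why: Catalytic hydrogenolysis of the nine benzyl ethers under neutral conditions; the cyclic benzylic O1–C2 ethers of flavan-3-ol oligomers are known to survive these conditions, and no stereocentre is touched.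

## Compound list

1 | (−)-epigallocatechin, (2R,3R) | Oc1cc(O)c2c(c1)O[C@H](c1cc(O)c(O)c(O)c1)[C@H](O)C2 | starting material
2 | 5,7,3',4',5'-penta-O-benzyl-(−)-epigallocatechin, (2R,3R) | c1c(OCc5ccccc5)cc(OCc5ccccc5)c2c1O[C@H](c1cc(OCc5ccccc5)c(OCc5ccccc5)c(OCc5ccccc5)c1)[C@H](O)C2 | intermediate
3 | 3,5,7,3',4',5'-hexa-O-benzyl-(−)-epigallocatechin, (2R,3R) | c1c(OCc5ccccc5)cc(OCc5ccccc5)c2c1O[C@H](c1cc(OCc5ccccc5)c(OCc5ccccc5)c(OCc5ccccc5)c1)[C@H](OCc1ccccc1)C2 | intermediate
4 | 8-bromo-3,5,7,3',4',5'-hexa-O-benzyl-(−)-epigallocatechin, (2R,3R) | Brc1c(OCc5ccccc5)cc(OCc5ccccc5)c2c1O[C@H](c1cc(OCc5ccccc5)c(OCc5ccccc5)c(OCc5ccccc5)c1)[C@H](OCc1ccccc1)C2 | intermediate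
5 | 4-(benzyloxy)-2-hydroxybenzaldehyde | O=Cc1ccc(OCc2ccccc2)cc1O | starting material
6 | 8-lithio-hexa-O-benzylepigallocatechin, (2R,3R) | [Li]c1c(OCc5ccccc5)cc(OCc5ccccc5)c2c1O[C@H](c1cc(OCc5ccccc5)c(OCc5ccccc5)c(OCc5ccccc5)c1)[C@H](OCc1ccccc1)C2 | intermediate (not isolated)
7 | sodium 5-(benzyloxy)-2-formylphenoxide | [Na+].[O-]c1cc(OCc2ccccc2)ccc1C=O | intermediate (not isolated)
8 | (4-benzyloxy-2-hydroxyphenyl)(hexa-O-benzylepigallocatechin-8-yl)methanol, both carbinol epimers, lower unit (2R,3R) | C(c5ccccc5)Oc1ccc(c(O)c1)C(O)c1c(OCc5ccccc5)cc(OCc5ccccc5)c2c1O[C@H](c1cc(OCc5ccccc5)c(OCc5ccccc5)c(OCc5ccccc5)c1)[C@H](OCc1ccccc1)C2 | intermediate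
9 | 1-[3,4-bis(benzyloxy)phenyl]ethanone | CC(=O)c1ccc(OCc2ccccc2)c(OCc2ccccc2)c1 | starting material
10 | 1-[3,4-bis(benzyloxy)phenyl]-1-(trimethylsilyloxy)ethene | C=C(O[Si](C)(C)C)c1ccc(OCc5ccccc5)c(OCc5ccccc5)c1 | intermediate
11 | ring A ortho-quinone methide, 3-(benzyloxy)-6-[(hexa-O-benzylepigallocatechin-8-yl)methylidene]cyclohexa-2,4-dien-1-one, exocyclic geometry not defined | O=C1C=C(OCc5ccccc5)C=CC1=Cc1c(OCc5ccccc5)cc(OCc5ccccc5)c2c1O[C@H](c1cc(OCc5ccccc5)c(OCc5ccccc5)c(OCc5ccccc5)c1)[C@H](OCc1ccccc1)C2 | intermediate (not isolated)
12 | (3R)-1-[3,4-bis(benzyloxy)phenyl]-3-(4-benzyloxy-2-hydroxyphenyl)-3-(hexa-O-benzylepigallocatechin-8-yl)propan-1-one | C(c5ccccc5)Oc1ccc(c(O)c1)[C@@H](CC(=O)c1ccc(OCc5ccccc5)c(OCc5ccccc5)c1)c1c(OCc5ccccc5)cc(OCc5ccccc5)c2c1O[C@H](c1cc(OCc5ccccc5)c(OCc5ccccc5)c(OCc5ccccc5)c1)[C@H](OCc1ccccc1)C2 | intermediate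
13 | (1R,3R)-1-[3,4-bis(benzyloxy)phenyl]-3-(4-benzyloxy-2-hydroxyphenyl)-3-(hexa-O-benzylepigallocatechin-8-yl)propan-1-ol | C(c5ccccc5)Oc1ccc(c(O)c1)[C@@H](C[C@@H](O)c1ccc(OCc5ccccc5)c(OCc5ccccc5)c1)c1c(OCc5ccccc5)cc(OCc5ccccc5)c2c1O[C@H](c1cc(OCc5ccccc5)c(OCc5ccccc5)c(OCc5ccccc5)c1)[C@H](OCc1ccccc1)C2 | intermediate
14 | (2S,4R)-7,3',4'-tri-O-benzylflavan-(4→8)-(2R,3R)-3,5,7,3',4',5'-hexa-O-benzylepigallocatechin | C(c5ccccc5)Oc1ccc2c(c1)O[C@H](c1ccc(OCc5ccccc5)c(OCc5ccccc5)c1)C[C@H]2c1c(OCc5ccccc5)cc(OCc5ccccc5)c2c1O[C@H](c1cc(OCc5ccccc5)c(OCc5ccccc5)c(OCc5ccccc5)c1)[C@H](OCc1ccccc1)C2 | intermediate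
15 | (2R,3R)-8-[(2S,4R)-2-(3,4-dihydroxyphenyl)-7-hydroxy-3,4-dihydro-2H-chromen-4-yl]-2-(3,4,5-trihydroxyphenyl)-3,4-dihydro-2H-chromene-3,5,7-triol | Oc1ccc2c(c1)O[C@H](c1ccc(O)c(O)c1)C[C@H]2c1c(O)cc(O)c2c1O[C@H](c1cc(O)c(O)c(O)c1)[C@H](O)C2 | target

## Step count and risks

Total: 9 steps. Longest linear sequence: 8 steps (steps 1, 2, 3, 4, 6, 7, 8, 9); step 5 is the side branch.

Step 6 (key step).
- Most likely failure: poor facial selectivity, because the enol silane is not anchored to the phosphate and the catalyst may be mismatched with the ring F centres.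
- Also possible: self-condensation of the electron-rich benzhydrol, premature hydrolysis of the enol silane, and cyclodehydration of the product.
- Fallback: a nucleophile that binds the catalyst at two points. From 9, Claisen acylation with diallyl carbonate and NaH would give allyl 3-[3,4-bis(benzyloxy)phenyl]-3-oxopropanoate F1. F1 would be added to 8 under the same type of chiral phosphoric acid (a known addition of β-dicarbonyl compounds to ortho-quinone methides) to give allyl 2-[(4-benzyloxy-2-hydroxyphenyl)(hexa-O-benzylepigallocatechin-8-yl)methyl]-3-[3,4-bis(benzyloxy)phenyl]-3-oxopropanoate F2, as epimers at the carbon between the carbonyl groups. Deallylation with Pd(PPh3)4 and morpholine and spontaneous decarboxylation of the β-keto acid would return the route to 12.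

Step 4.
- Most likely failure: sluggish addition of the hindered aryllithium to the deactivated phenoxide aldehyde, with proton quench back to 3, and ionisation of the benzhydrol on work-up or silica.
- Fallback: mask the phenol covalently. From 5, allylation (allyl bromide, K2CO3) would give 2-(allyloxy)-4-(benzyloxy)benzaldehyde F3. Addition of 6 would give [2-(allyloxy)-4-(benzyloxy)phenyl](hexa-O-benzylepigallocatechin-8-yl)methanol F4. Neutral deallylation with Pd(PPh3)4 and morpholine would come back at 8.

Step 8.
- Most likely failure: ionisation of the activated, electron-rich benzylic alkoxyphosphonium ion, leading to loss of stereochemical fidelity at C2 (the 2,4-cis epimer, a separable diastereomer) or elimination to a styrene.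
- Fallback: close O1–C8a instead of O1–C2, with retention at the carbinol. From 12, triflation of the phenol (PhNTf2, Cs2CO3) would give 5-(benzyloxy)-2-[(1R)-3-[3,4-bis(benzyloxy)phenyl]-1-(hexa-O-benzylepigallocatechin-8-yl)-3-oxopropyl]phenyl trifluoromethanesulfonate F5. Reduction with the (R)-oxazaborolidine and BH3·SMe2 would give the (1R,3S)-carbinol 5-(benzyloxy)-2-[(1R,3S)-3-[3,4-bis(benzyloxy)phenyl]-3-hydroxy-1-(hexa-O-benzylepigallocatechin-8-yl)propyl]phenyl trifluoromethanesulfonate F6. Intramolecular aryl C–O coupling (Pd(OAc)2, 2-(di-tert-butylphosphino)biphenyl, Cs2CO3, toluene, 80 °C) would then return to 14.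

Step 7.
- Most likely failure: uncatalysed background reduction by the aryloxyborane formed from the free phenol, or withdrawal of the ketone into its hemiketal, lowering catalyst control at the carbinol.
- Fallback: change the hydride source and mechanism to transfer hydrogenation with RuCl(p-cymene)[(R,R)-TsDPEN] and HCO2H/Et3N, which tolerates free phenols and should give the same (R)-carbinol. It sets out from 12 and returns at 13 with no new compound.

Further compounds
F1 | step 6 | allyl 3-[3,4-bis(benzyloxy)phenyl]-3-oxopropanoate | C=CCOC(=O)CC(=O)c1ccc(OCc2ccccc2)c(OCc2ccccc2)c1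
F2 | step 6 | allyl 2-[(4-benzyloxy-2-hydroxyphenyl)(hexa-O-benzylepigallocatechin-8-yl)methyl]-3-[3,4-bis(benzyloxy)phenyl]-3-oxopropanoate, benzylic carbon as in 12, epimers at C2 of the propanoate | C(c5ccccc5)Oc1ccc(c(O)c1)[C@@H](C(C(=O)OCC=C)C(=O)c1ccc(OCc5ccccc5)c(OCc5ccccc5)c1)c1c(OCc5ccccc5)cc(OCc5ccccc5)c2c1O[C@H](c1cc(OCc5ccccc5)c(OCc5ccccc5)c(OCc5ccccc5)c1)[C@H](OCc1ccccc1)C2
F3 | step 4 | 2-(allyloxy)-4-(benzyloxy)benzaldehyde | O=Cc1ccc(OCc2ccccc2)cc1OCC=C
F4 | step 4 | [2-(allyloxy)-4-(benzyloxy)phenyl](hexa-O-benzylepigallocatechin-8-yl)methanol, carbinol epimers | C(c5ccccc5)Oc1ccc(c(OCC=C)c1)C(O)c1c(OCc5ccccc5)cc(OCc5ccccc5)c2c1O[C@H](c1cc(OCc5ccccc5)c(OCc5ccccc5)c(OCc5ccccc5)c1)[C@H](OCc1ccccc1)C2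
F5 | step 8 | 5-(benzyloxy)-2-[(1R)-3-[3,4-bis(benzyloxy)phenyl]-1-(hexa-O-benzylepigallocatechin-8-yl)-3-oxopropyl]phenyl trifluoromethanesulfonate | C(c5ccccc5)Oc1ccc(c(OS(=O)(=O)C(F)(F)F)c1)[C@@H](CC(=O)c1ccc(OCc5ccccc5)c(OCc5ccccc5)c1)c1c(OCc5ccccc5)cc(OCc5ccccc5)c2c1O[C@H](c1cc(OCc5ccccc5)c(OCc5ccccc5)c(OCc5ccccc5)c1)[C@H](OCc1ccccc1)C2
F6 | step 8 | 5-(benzyloxy)-2-[(1R,3S)-3-[3,4-bis(benzyloxy)phenyl]-3-hydroxy-1-(hexa-O-benzylepigallocatechin-8-yl)propyl]phenyl trifluoromethanesulfonate | C(c5ccccc5)Oc1ccc(c(OS(=O)(=O)C(F)(F)F)c1)[C@@H](C[C@H](O)c1ccc(OCc5ccccc5)c(OCc5ccccc5)c1)c1c(OCc5ccccc5)cc(OCc5ccccc5)c2c1O[C@H](c1cc(OCc5ccccc5)c(OCc5ccccc5)c(OCc5ccccc5)c1)[C@H](OCc1ccccc1)C2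
F0 | step 7 | none | none
A1 | alternative 1 | (E)-3-(hexa-O-benzylepigallocatechin-8-yl)prop-2-enal | O=C/C=C/c1c(OCc5ccccc5)cc(OCc5ccccc5)c2c1O[C@H](c1cc(OCc5ccccc5)c(OCc5ccccc5)c(OCc5ccccc5)c1)[C@H](OCc1ccccc1)C2
A2 | alternative 1 | 3-(benzyloxy)phenol | Oc1cccc(OCc2ccccc2)c1
A3 | alternative 1 | 7-benzyloxy-4-(hexa-O-benzylepigallocatechin-8-yl)chroman-2-ol, anomers, C4 as in the target | C(c5ccccc5)Oc1ccc2c(c1)OC(O)C[C@H]2c1c(OCc5ccccc5)cc(OCc5ccccc5)c2c1O[C@H](c1cc(OCc5ccccc5)c(OCc5ccccc5)c(OCc5ccccc5)c1)[C@H](OCc1ccccc1)C2
A4 | alternative 2 | octa-O-benzyl target with the lower C3 as ketone (flavan-3-one), lower C2 epimerising | C(c5ccccc5)Oc1ccc2c(c1)O[C@H](c1ccc(OCc5ccccc5)c(OCc5ccccc5)c1)C[C@H]2c1c(OCc5ccccc5)cc(OCc5ccccc5)c2c1OC(c1cc(OCc5ccccc5)c(OCc5ccccc5)c(OCc5ccccc5)c1)C(=O)C2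
A5 | alternative 2 | octa-O-benzyl target with free lower 3-hydroxyl, lower (2R,3R) | C(c5ccccc5)Oc1ccc2c(c1)O[C@H](c1ccc(OCc5ccccc5)c(OCc5ccccc5)c1)C[C@H]2c1c(OCc5ccccc5)cc(OCc5ccccc5)c2c1O[C@H](c1cc(OCc5ccccc5)c(OCc5ccccc5)c(OCc5ccccc5)c1)[C@H](O)C2
A6 | alternative 3 | 6-benzyloxy-3-(hexa-O-benzylepigallocatechin-8-yl)indan-1-one, C3 corresponding to C4 of the target | C(c5ccccc5)Oc1ccc2c(c1)C(=O)C[C@H]2c1c(OCc5ccccc5)cc(OCc5ccccc5)c2c1O[C@H](c1cc(OCc5ccccc5)c(OCc5ccccc5)c(OCc5ccccc5)c1)[C@H](OCc1ccccc1)C2
A7 | alternative 3 | 7-benzyloxy-4-(hexa-O-benzylepigallocatechin-8-yl)chroman-2-one, C4 as in the target | C(c5ccccc5)Oc1ccc2c(c1)OC(=O)C[C@H]2c1c(OCc5ccccc5)cc(OCc5ccccc5)c2c1O[C@H](c1cc(OCc5ccccc5)c(OCc5ccccc5)c(OCc5ccccc5)c1)[C@H](OCc1ccccc1)C2
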